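## Retrosynthetic overview
1. Target **13** ⇒ C3‑O acetylation and a Mitsunobu C11–O–aryl bond to umbelliferone **11** ⇒ 3β,11‑diol **10**.
2. **10** ⇒ 4,4‑dimethyl‑3‑ketone **9** ⇒ reductive methylation of 4‑methylene‑3‑ketone **8** ⇒ enol silane **7** ⇒ cis‑selective Me2CuLi addition (C5‑Me) to Δ4‑3‑one **6**. The three contiguous quaternary carbons are built outward from C10: C10, then C5, then C4.
3. The ring‑B array of **6** (C8=CH2, 9α‑H, 9β‑CH2OH) ⇒ Pd/formate hydrogenolysis of spiro vinyl‑oxirane **4** ⇒ α‑methylenation and LiCH2Cl addition at the C9 ketone. This is done first, while the bicycle is a rigid octalin with only its α face open.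
4. No ring is formed in the route. Both carbocycles and C10 come from (S)‑Wieland–Miescher ketone **1**, and the coumarin comes from **11**. In the final cis‑decalin the C9 side chain is axial and contra‑thermodynamic, so C9 is never α to a carbonyl once it is set.

**Assumption:** the SMILES is taken literally. It gives C27H34O5, a cis‑decalin with a methyl on both ring‑fusion carbons.

**Numbering (drimane type):** ring A is C1–C5 plus C10, and ring B is C5–C10. C11 is the CH2 on C9 and C12 is the exocyclic CH2 on C8. β is the face carrying the C10 methyl. In the target, 3‑OAc, 5‑Me, 10‑Me and 9‑CH2OAr are all β, which corresponds to 3S,5S,9S,10R.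

## Route

**Step 1**
Reactants: **1** (S)‑(+)‑Wieland–Miescher ketone
Product: **2** the C3 1,3‑dithiolane of **1** (Δ4 retained, C9 ketone free, 10β‑Me)
Conditions: HSCH2CH2SH, p‑TsOH, AcOH, rt
Reagents that add atoms: ethane‑1,2‑dithiol, SCCS
Why: In this chemoselective thioketalisation the conjugated carbonyl reacts through a stabilised allylic thionium ion, while the neopentyl C9 ketone is too hindered to react.

**Step 2**
Reactants: **2**
Product: **3** the 8(12)‑methylene‑9‑ketone (exo‑methylene enone, dithiolane intact)
Conditions: (CH2O)n, i‑Pr2NH·TFA, cat. TFA, THF, reflux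
Reagents that add atoms: formaldehyde (as paraformaldehyde), C=O
Why: In this one‑pot Mannich condensation/elimination (α‑methylenation), C8 is the only enolisable position of the C9 ketone because C10 is quaternary.

**Step 3**
Reactants: **3**
Product: **4** the spiro 9,11‑oxirane (O on the β face, C11H2 on the α face), with C8=C12H2 retained
Conditions: ClCH2I, MeLi·LiBr, THF, −78 °C → rt
Reagents that add atoms: chloroiodomethane, ClCI
Why: The hard carbenoid LiCH2Cl adds 1,2 to the enone from the α face, anti to the axial C10 methyl, and the chlorohydrin alkoxide closes to the epoxide (Darzens/Matteson‑type epoxidation), which fixes C9.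

**Step 4**
Reactants: **4**
Product: **5** the 9β‑hydroxymethyl (9α‑H) 8(12)‑ene, dithiolane intact
Conditions: Pd2(dba)3·CHCl3 (5 mol %), n‑Bu3P, HCO2H/Et3N, THF, rt → 40 °C
Reagents that add atoms: none
Why: In this Tsuji‑type Pd/formate hydrogenolysis of an alkenyl oxirane, Pd ionises C9–O from the open α face and transfers hydride to the more substituted allyl terminus, giving net inversion at C9 (9α‑H, 9β‑CH2OH) and the exocyclic alkene.

**Step 5**
Reactants: **5**
Product: **6** 11‑hydroxy‑Δ4,8(12)‑dien‑3‑one
Conditions: MeI, CaCO3, MeCN/H2O 9:1, 55 °C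
Reagents that add atoms: water, O
Why: This alkylative dethioketalisation (S‑methylation followed by hydrolysis) is neutral, so the 1,1‑disubstituted alkene, the alcohol and C9 are untouched.

**Step 6**
Reactants: **6**
Product: **7** the 5β,10β‑dimethyl cis‑decalin as its C3 TES enol ether (Δ3) and C11 TES ether
Conditions: Me2CuLi (4 equiv), TESCl (6 equiv), Et2O/THF, −78 → −20 °C, then Et3N
Reagents that add atoms: lithium dimethylcuprate, [Li+].C[Cu-]C; chlorotriethylsilane, CC[Si](Cl)(CC)CC
Why: Silyl‑accelerated cuprate conjugate addition to a 10‑methyl‑octalone proceeds by stereoelectronic axial attack on the folded half‑chair, placing the C5 methyl cis to the C10 methyl, while TESCl traps the regiospecific C3/C4 enolate and protects C11‑OH in the same operation.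

**Step 7**
Reactants: **7**
Product: **8** the 4‑methylene‑3‑ketone (C11‑OTES)
Conditions: CH2=NMe2+ I−, CH2Cl2, rt; then MeI; then DBU
Reagents that add atoms: Eschenmoser's salt, C=[N+](C)C.[I-]
Why: A Mannich reaction of the enol silane followed by Hofmann‑type elimination places the new carbon only at C4.

**Step 8**
Reactants: **8**
Product: **9** the 4,4‑dimethyl‑3‑ketone (C11‑OTES)
Conditions: L‑Selectride, THF, −78 °C; then MeI, DMPU, −78 °C → rt; NaOH/H2O2 work‑up
Reagents that add atoms: iodomethane, CI
Why: In this conjugate reduction/enolate alkylation (reductive methylation), hydride adds to the unhindered exo‑CH2 and the resulting C3=C4 enolate can only be methylated at C4, completing the C4/C5/C10 quaternary triad with no new stereocentre.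

**Step 9**
Reactants: **9**
Product: **10** the 3β,11‑diol
Conditions: Li, NH3(l)/THF, t‑BuOH, −78 °C; NH4Cl; then AcOH/THF/H2O 3:1:1, rt
Reagents that add atoms: none
Why: Once C4 is quaternary the cis‑decalin adopts the chair–chair form with C4 equatorial on ring B, in which 3β‑OH is equatorial and 3α‑OH would be 1,3‑diaxial with C6, so thermodynamically controlled dissolving‑metal reduction gives the 3β (S) alcohol, and mild acid then removes the TES group.

**Step 10**
Reactants: **10**; **11** umbelliferone (7‑hydroxycoumarin)
Product: **12** the 3β‑hydroxy 11‑(umbelliferyl) ether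
Conditions: PPh3, DIAD, THF, 0 → 40 °C
Reagents that add atoms: none (both partners are numbered reactants)
Why: Mitsunobu etherification couples the acidic phenol only at the primary C11‑OH, because the neopentyl secondary C3‑OH cannot undergo SN2, and no stereocentre is involved.

**Step 11**
Reactants: **12**
Product: **13** the target
Conditions: Ac2O, pyridine, cat. DMAP, CH2Cl2, rt
Reagents that add atoms: acetic anhydride, CC(=O)OC(C)=O
Why: DMAP‑catalysed O‑acylation of the equatorial 3β‑OH proceeds with retention, and the coumarin and the alkene are inert.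

## Compound list
1 | (S)‑(+)‑Wieland–Miescher ketone, (8aS)‑8a‑methyl‑3,4,8,8a‑tetrahydronaphthalene‑1,6(2H,7H)‑dione | C[C@]12CCC(=O)C=C1CCCC2=O | starting material
2 | C3 1,3‑dithiolane of 1 (Δ4, 9‑oxo, 10β‑Me) | C1CCC2=CC3(SCCS3)CC[C@]2(C)C1=O | intermediate
3 | 8(12)‑methylene‑9‑oxo dithiolane | C=C1CCC2=CC3(SCCS3)CC[C@]2(C)C1=O | intermediate
4 | spiro 9,11‑oxirane (O β, CH2 α), 8(12)‑ene, dithiolane | C=C1CCC2=CC3(SCCS3)CC[C@]2(C)[C@]14CO4 | intermediate
5 | 9β‑CH2OH, 9α‑H, 8(12)‑ene, dithiolane | C=C1CCC2=CC3(SCCS3)CC[C@]2(C)[C@H]1CO | intermediate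
6 | 11‑hydroxy‑Δ4,8(12)‑dien‑3‑one | C=C1CCC2=CC(=O)CC[C@]2(C)[C@H]1CO | intermediate
7 | 5β,10β‑dimethyl cis‑decalin, 3‑OTES Δ3‑enol ether, 11‑OTES | C=C1CC[C@]2(C)C=C(O[Si](CC)(CC)CC)CC[C@]2(C)[C@H]1CO[Si](CC)(CC)CC | intermediate
8 | 4‑methylene‑3‑ketone, 11‑OTES | C=C1CC[C@]2(C)C(=C)C(=O)CC[C@]2(C)[C@H]1CO[Si](CC)(CC)CC | intermediate
9 | 4,4‑dimethyl‑3‑ketone, 11‑OTES | C=C1CC[C@]2(C)C(C)(C)C(=O)CC[C@]2(C)[C@H]1CO[Si](CC)(CC)CC | intermediate
10 | 3β,11‑diol (3S,5S,9S,10R) | C=C1CC[C@]2(C)C(C)(C)[C@@H](O)CC[C@]2(C)[C@H]1CO | intermediate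
11 | umbelliferone (7‑hydroxycoumarin) | Oc1ccc2ccc(=O)oc2c1 | starting material
12 | 3β‑hydroxy 11‑umbelliferyl ether | C=C1CC[C@]2(C)C(C)(C)[C@@H](O)CC[C@]2(C)[C@H]1COc1ccc2ccc(=O)oc2c1 | intermediate
13 | (2S,4aR,5S,8aS)‑1,1,4a,8a‑tetramethyl‑6‑methylidene‑5‑[(2‑oxochromen‑7‑yl)oxymethyl]decahydronaphthalen‑2‑yl acetate | C=C1CC[C@]2(C)C(C)(C)[C@@H](OC(C)=O)CC[C@]2(C)[C@H]1COc1ccc2ccc(=O)oc2c1 | target

## Totals and risks
**Total steps:** 11. **Longest linear sequence:** 11 (fully linear from **1**; **11** is purchased).

**Three steps most likely to fail**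

1. **Step 8, C‑methylation next to quaternary C5.**
   - Problem: creating the third contiguous quaternary carbon forces the ring flip that makes C11 axial. O‑methylation or proton transfer may compete.
   - Fallback: trap the Selectride enolate as its TMS enol ether. Form the last C–C bond by Furukawa cyclopropanation of that electron‑rich enol ether, then open the siloxycyclopropane with base (Conia‑type α‑methylation). This replaces the SN2 alkylation with a carbenoid addition.

2. **Step 4, Pd/formate hydrogenolysis.**
   - Problem: the C9–O bond is equatorial and poorly aligned with the alkene π system, C9 is very hindered, and the dithiolane may slow the Pd catalyst.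
   - Fallback: open **4** in the SN2′ sense to the Δ8(9)‑11,12‑diol. Then apply a Myers reductive allylic transposition (NBSH, PPh3, DEAD) at the less hindered C12‑OH. Sigmatropic loss of N2 delivers H to C9 from the open α face and forms C8=CH2 without any metal hydride.

3. **Step 10, SN2 at the axial C11.**
   - Problem: C11 is β‑branched and 1,3‑diaxial with the C5 methyl.
   - Fallback: form the bond at the aryl carbon instead. Acetylate C3 while C11 is still silylated, desilylate, then carry out a Pd‑catalysed C–O coupling (t‑BuBrettPhos‑Pd, Cs2CO3, toluene) of the primary alcohol with 7‑bromocoumarin or umbelliferone triflate.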